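**Retrosynthetic overview**
1. Target 25 comes from 24 by one Lewis-acid unmasking (BCl3 removes the peri 5-O-methyl and the O-isopropyl group).
2. Ring C of 24 comes from the spiro furanone-dienone 23 by a 1,2-acyl shift (dienone–phenol rearrangement, five- to six-membered ring); 23 comes from the 4-acylphenol 22 by oxidative ipso spiro-etherification.
3. 22, with both stereocentres, comes from enol silane 10 and aldehyde 20 by a catalytic anti-selective Mukaiyama aldol.
4. 10 comes from resorcinol 1 and amide 7 (ring A is carried as a symmetric 4-hydroxy-3,5-dimethoxyphenyl ring); 20 comes from catechol 11 (ring B).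
5. Ring order: rings A and B are present from the start as benzene rings; ring C is made last, first as a spiro furanone on dearomatised ring A, then expanded to the pyranone as ring A rearomatises.

Assumption 1: the SMILES is read as (2R,3R), the 2,3-trans flavanonol 3-methyl ether; all descriptors below refer to this.
Assumption 2: the (S,S) bisphosphoramide in step 11 sends the enolate to the Si face of the aldehyde (mirror image of the Re-face attack associated with the (R,R) catalyst); if the sense is the reverse, the (R,R) catalyst is used.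

**Route**

Step 1
Reactants: 1 resorcinol
Product: 2 1,3-dimethoxybenzene
Conditions: Me2SO4 (2.2 equiv), aq NaOH, 10 → 90 °C
Reagents that add atoms: dimethyl sulfate COS(=O)(=O)OC
Why: Williamson O-methylation of the bis-phenoxide on dimethyl sulfate is a high-yielding SN2 reaction.

Step 2
Reactants: 2 1,3-dimethoxybenzene
Product: 5 2,6-dimethoxyphenol, via (2,6-dimethoxyphenyl)lithium 3 (not isolated), via dimethyl (2,6-dimethoxyphenyl)boronate 4 (not isolated)
Conditions: n-BuLi, THF, 0 °C → rt; B(OMe)3, −78 °C → rt; AcOH, 30% H2O2, 0 °C → rt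
Reagents that add atoms: n-butyllithium CCCC[Li] (lithium of 3 only); trimethyl borate COB(OC)OC (boron group of 4 only); hydrogen peroxide OO (hydroxyl oxygen of 5)
Why: Directed ortho-metalation puts lithium between the two methoxy groups, and borylation followed by peroxide oxidation (aryl shift from boron to oxygen) turns C–Li into C–OH.

Step 3
Reactants: 5 2,6-dimethoxyphenol
Product: 6 4-bromo-2,6-dimethoxyphenol
Conditions: NBS (1.0 equiv), CH2Cl2, −45 °C → rt
Reagents that add atoms: N-bromosuccinimide O=C1CCC(=O)N1Br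
Why: Electrophilic aromatic bromination goes para to the free hydroxyl because both ortho positions carry methoxy groups.

Step 4
Reactants: 6 4-bromo-2,6-dimethoxyphenol; 7 2-methoxy-N,N-dimethylacetamide
Product: 9 1-(4-hydroxy-3,5-dimethoxyphenyl)-2-methoxyethan-1-one, via lithium 4-lithio-2,6-dimethoxyphenolate 8 (not isolated)
Conditions: n-BuLi (1.0 equiv) then t-BuLi (2.0 equiv), THF, −78 °C; 7 (1.2 equiv), −78 → 0 °C; 1 M HCl
Reagents that add atoms: n-butyllithium CCCC[Li] and tert-butyllithium CC(C)(C)[Li] (they supply only the two lithium atoms of 8; no reagent atom remains in 9)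
Why: Deprotonation and bromine–lithium exchange give an aryllithium that adds once to the tertiary amide, whose methoxy-chelated tetrahedral adduct survives until acidic work-up (ketone synthesis by acyl substitution of an amide).

Step 5
Reactants: 9 1-(4-hydroxy-3,5-dimethoxyphenyl)-2-methoxyethan-1-one
Product: 10 trimethyl{[(Z)-2-methoxy-1-{3,5-dimethoxy-4-[(trimethylsilyl)oxy]phenyl}ethenyl]oxy}silane
Conditions: TMSOTf (2.3 equiv), Et3N (3 equiv), CH2Cl2, 0 °C → rt; pentane, filtration under argon
Reagents that add atoms: trimethylsilyl triflate C[Si](C)(C)OS(=O)(=O)C(F)(F)F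
Why: Soft enolisation and silylation give the Z enol silane (the aryl group avoids allylic strain with the methoxy group) and mask the phenol in the same operation.

Step 6
Reactants: 11 catechol
Product: 12 1,2-dimethoxybenzene
Conditions: Me2SO4 (2.2 equiv), aq NaOH, 10 → 90 °C
Reagents that add atoms: dimethyl sulfate COS(=O)(=O)OC
Why: Williamson O-methylation, as in step 1.

Step 7
Reactants: 12 1,2-dimethoxybenzene
Product: 15 2,3-dimethoxyphenol, via (2,3-dimethoxyphenyl)lithium 13 (not isolated), via dimethyl (2,3-dimethoxyphenyl)boronate 14 (not isolated)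
Conditions: n-BuLi, TMEDA, Et2O, 0 °C → rt; B(OMe)3, −78 °C → rt; AcOH, 30% H2O2, 0 °C → rt
Reagents that add atoms: n-butyllithium CCCC[Li] (lithium of 13 only); trimethyl borate COB(OC)OC (boron group of 14 only); hydrogen peroxide OO (hydroxyl oxygen of 15)
Why: Directed ortho-metalation next to a methoxy group followed by borylation and peroxide oxidation installs the third contiguous oxygen.

Step 8
Reactants: 15 2,3-dimethoxyphenol
Product: 16 1,2-dimethoxy-3-(propan-2-yloxy)benzene
Conditions: 2-bromopropane, K2CO3, DMF, 60 °C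
Reagents that add atoms: 2-bromopropane CC(C)Br
Why: Williamson etherification; the isopropyl group has no arene C–H bonds to compete in step 9 and is cleaved by BCl3 in step 13.

Step 9
Reactants: 16 1,2-dimethoxy-3-(propan-2-yloxy)benzene
Product: 18 5-bromo-1,2-dimethoxy-3-(propan-2-yloxy)benzene, via aryl pinacol boronate 17 (not isolated)
Conditions: [Ir(OMe)(cod)]2 (1.5 mol %), 4,4'-di-tert-butyl-2,2'-bipyridine (3 mol %), B2pin2 (1.0 equiv), THF, 80 °C; then CuBr2 (3 equiv), MeOH/H2O, 80 °C
Reagents that add atoms: bis(pinacolato)diboron CC1(C)OB(OC1(C)C)B1OC(C)(C)C(C)(C)O1 (boron group of 17 only); copper dibromide Br[Cu]Br (bromine of 18)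
Why: Sterically controlled iridium-catalysed C–H borylation reacts only at C5, the one C–H with no ortho substituent, and copper-mediated bromodeboronation converts C–B into C–Br in the same flask.

Step 10
Reactants: 18 5-bromo-1,2-dimethoxy-3-(propan-2-yloxy)benzene
Product: 20 3,4-dimethoxy-5-(propan-2-yloxy)benzaldehyde, via [3,4-dimethoxy-5-(propan-2-yloxy)phenyl]lithium 19 (not isolated)
Conditions: n-BuLi, THF, −78 °C; DMF, −78 °C → rt; 1 M HCl
Reagents that add atoms: n-butyllithium CCCC[Li] (lithium of 19 only); N,N-dimethylformamide CN(C)C=O (formyl group of 20)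
Why: Bromine–lithium exchange followed by Bouveault formylation with DMF is a standard aldehyde synthesis.

Step 11
Reactants: 10 trimethyl{[(Z)-2-methoxy-1-{3,5-dimethoxy-4-[(trimethylsilyl)oxy]phenyl}ethenyl]oxy}silane; 20 3,4-dimethoxy-5-(propan-2-yloxy)benzaldehyde
Product: 22 (2R,3R)-3-[3,4-dimethoxy-5-(propan-2-yloxy)phenyl]-3-hydroxy-1-(4-hydroxy-3,5-dimethoxyphenyl)-2-methoxypropan-1-one, via trichlorosilyl aldolate 21 (not isolated)
Conditions: SiCl4 (2 equiv), (S,S)-bisphosphoramide (two N,N'-dimethyl-1,1'-binaphthyl-2,2'-diamine phosphoramide units joined by an N,N'-dimethylpentane-1,5-diamine tether, 5 mol %), i-Pr2NEt (10 mol %), CH2Cl2, −78 °C; aq KF/KH2PO4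
Reagents that add atoms: silicon tetrachloride Cl[Si](Cl)(Cl)Cl (SiCl3 group of 21 only; no reagent atom remains in 22)
Why: In this Denmark-type Lewis-base-catalysed Mukaiyama aldol the phosphoramide-bound trichlorosilyl cation activates the aldehyde, the open transition state of an α-methoxy enol silane with a bulky acyl substituent gives the anti adduct, and Si-face attack fixes the 3R carbinol, so both stereocentres (2R,3R) are set here.

Step 12
Reactants: 22 (2R,3R)-3-[3,4-dimethoxy-5-(propan-2-yloxy)phenyl]-3-hydroxy-1-(4-hydroxy-3,5-dimethoxyphenyl)-2-methoxypropan-1-one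
Product: 24 (2R,3R)-2-[3,4-dimethoxy-5-(propan-2-yloxy)phenyl]-6-hydroxy-3,5,7-trimethoxy-2,3-dihydro-4H-chromen-4-one, via spirodienone 23 (not isolated)
Conditions: PhI(OAc)2 (1.0 equiv, slow addition), CF3CH2OH/CH2Cl2 (1:4), −40 °C; then BF3·OEt2 (20 mol %), −40 → 0 °C
Reagents that add atoms: none
Why: Proposed new method: PhI(OAc)2 converts the 4-acyl-2,6-dimethoxyphenol into an aryloxy-iodane whose acyl-bearing para carbon is the only ring position the C3 hydroxyl can reach (five-membered ring), so ipso spiro-etherification gives 23 with both stereocentres untouched, and BF3 then triggers a dienone–phenol 1,2-acyl shift in which the acyl carbon migrates (the cation left behind is an oxocarbenium ion, and the two ortho carbons are equivalent by symmetry), expanding the furanone to the chromanone as ring A rearomatises with its 6-OH between two methoxy groups; the closest known reaction types are oxidative phenol ipso-spirocyclisation (grisan formation from 4'-hydroxybenzophenones, PhI(OAc)2 spiro-etherification of 4-(hydroxyalkyl)phenols) and the acyl-migrating dienone–phenol rearrangement (grisadienedione to xanthone), neither of which has been shown on an aliphatic β-hydroxy 4-acylphenol.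

Step 13
Reactants: 24 (2R,3R)-2-[3,4-dimethoxy-5-(propan-2-yloxy)phenyl]-6-hydroxy-3,5,7-trimethoxy-2,3-dihydro-4H-chromen-4-one
Product: 25 (2R,3R)-5,6-dihydroxy-2-(3-hydroxy-4,5-dimethoxyphenyl)-3,7-dimethoxy-2,3-dihydro-4H-chromen-4-one
Conditions: BCl3 (6 equiv), CH2Cl2, −78 → 0 °C; MeOH, then aq NaHCO3
Reagents that add atoms: none
Why: Chelation-controlled Lewis-acid ether cleavage: boron bound between the C4 carbonyl and the 5-methoxy oxygen removes only that methyl group, and BCl3 also cleaves the secondary isopropyl ether, while the other methyl ethers and both stereocentres stay intact.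

**Compound list**
1 | resorcinol | Oc1cccc(O)c1 | starting material
2 | 1,3-dimethoxybenzene | COc1cccc(OC)c1 | intermediate
3 | (2,6-dimethoxyphenyl)lithium | [Li]c1c(OC)cccc1OC | intermediate (not isolated)
4 | dimethyl (2,6-dimethoxyphenyl)boronate | COB(OC)c1c(OC)cccc1OC | intermediate (not isolated)
5 | 2,6-dimethoxyphenol | COc1cccc(OC)c1O | intermediate
6 | 4-bromo-2,6-dimethoxyphenol | COc1cc(Br)cc(OC)c1O | intermediate
7 | 2-methoxy-N,N-dimethylacetamide | COCC(=O)N(C)C | starting material
8 | lithium 4-lithio-2,6-dimethoxyphenolate | [Li]Oc1c(OC)cc([Li])cc1OC | intermediate (not isolated)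
9 | 1-(4-hydroxy-3,5-dimethoxyphenyl)-2-methoxyethan-1-one | COCC(=O)c1cc(OC)c(O)c(OC)c1 | intermediate
10 | trimethyl{[(Z)-2-methoxy-1-{3,5-dimethoxy-4-[(trimethylsilyl)oxy]phenyl}ethenyl]oxy}silane | CO/C=C(\O[Si](C)(C)C)c1cc(OC)c(O[Si](C)(C)C)c(OC)c1 | intermediate
11 | catechol | Oc1ccccc1O | starting material
12 | 1,2-dimethoxybenzene | COc1ccccc1OC | intermediate
13 | (2,3-dimethoxyphenyl)lithium | [Li]c1cccc(OC)c1OC | intermediate (not isolated)
14 | dimethyl (2,3-dimethoxyphenyl)boronate | COB(OC)c1cccc(OC)c1OC | intermediate (not isolated)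
15 | 2,3-dimethoxyphenol | COc1cccc(O)c1OC | intermediate
16 | 1,2-dimethoxy-3-(propan-2-yloxy)benzene | COc1cccc(OC(C)C)c1OC | intermediate
17 | 2-[3,4-dimethoxy-5-(propan-2-yloxy)phenyl]-4,4,5,5-tetramethyl-1,3,2-dioxaborolane | COc1cc(cc(OC(C)C)c1OC)B1OC(C)(C)C(C)(C)O1 | intermediate (not isolated)
18 | 5-bromo-1,2-dimethoxy-3-(propan-2-yloxy)benzene | COc1cc(Br)cc(OC(C)C)c1OC | intermediate
19 | [3,4-dimethoxy-5-(propan-2-yloxy)phenyl]lithium | [Li]c1cc(OC)c(OC)c(OC(C)C)c1 | intermediate (not isolated)
20 | 3,4-dimethoxy-5-(propan-2-yloxy)benzaldehyde | COc1cc(C=O)cc(OC(C)C)c1OC | intermediate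
21 | (2R,3R)-1-{3,5-dimethoxy-4-[(trimethylsilyl)oxy]phenyl}-3-[3,4-dimethoxy-5-(propan-2-yloxy)phenyl]-2-methoxy-3-[(trichlorosilyl)oxy]propan-1-one | COc1cc(cc(OC)c1O[Si](C)(C)C)C(=O)[C@H](OC)[C@@H](c1cc(OC(C)C)c(OC)c(OC)c1)O[Si](Cl)(Cl)Cl | intermediate (not isolated)
22 | (2R,3R)-3-[3,4-dimethoxy-5-(propan-2-yloxy)phenyl]-3-hydroxy-1-(4-hydroxy-3,5-dimethoxyphenyl)-2-methoxypropan-1-one | COc1cc(cc(OC)c1O)C(=O)[C@H](OC)[C@@H](c1cc(OC(C)C)c(OC)c(OC)c1)O | intermediate
23 | (2R,3R)-2-[3,4-dimethoxy-5-(propan-2-yloxy)phenyl]-3,7,9-trimethoxy-1-oxaspiro[4.5]deca-6,9-diene-4,8-dione | O=C1[C@H](OC)[C@@H](c2cc(OC(C)C)c(OC)c(OC)c2)OC13C=C(OC)C(=O)C(OC)=C3 | intermediate (not isolated)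
24 | (2R,3R)-2-[3,4-dimethoxy-5-(propan-2-yloxy)phenyl]-6-hydroxy-3,5,7-trimethoxy-2,3-dihydro-4H-chromen-4-one | COc1cc2c(c(OC)c1O)C(=O)[C@H](OC)[C@@H](c1cc(OC(C)C)c(OC)c(OC)c1)O2 | intermediate
25 | (2R,3R)-5,6-dihydroxy-2-(3-hydroxy-4,5-dimethoxyphenyl)-3,7-dimethoxy-2,3-dihydro-4H-chromen-4-one (CNP0075601.1) | COc1cc2c(c(O)c1O)C(=O)[C@H](OC)[C@@H](c1cc(O)c(OC)c(OC)c1)O2 | target

**Step count and risks**
Total steps: 13. Longest linear sequence: 8 (steps 1–5 or steps 6–10, then 11–13).

Risk 1, step 12 (the new reaction). The spiro-etherification at an acyl-bearing carbon may be slow, or product 24 may be over-oxidised. The fallback rebuilds ring A with known reactions so that the acyl group already sits ortho to the future ring oxygen. It sets out from 5 and uses aldehyde 20. O2 with Co(salen) in DMF oxidises 5 to 2,6-dimethoxycyclohexa-2,5-diene-1,4-dione F1, and Na2S2O4 reduces this to 2,6-dimethoxybenzene-1,4-diol F2. A Hoesch reaction of F2 with methoxyacetonitrile (ZnCl2, HCl, Et2O) gives 1-(3,6-dihydroxy-2,4-dimethoxyphenyl)-2-methoxyethan-1-iminium chloride F3, which hot water hydrolyses to 1-(3,6-dihydroxy-2,4-dimethoxyphenyl)-2-methoxyethan-1-one F4. Claisen–Schmidt condensation of F4 with 20 (KOH, EtOH, under argon) gives (2Z)-1-(3,6-dihydroxy-2,4-dimethoxyphenyl)-3-[3,4-dimethoxy-5-(propan-2-yloxy)phenyl]-2-methoxyprop-2-en-1-one F5. Oxa-Michael ring closure (NaOAc, EtOH, reflux) gives the racemic trans chromanone F6, and preparative chromatography on a chiral stationary phase delivers the (2R,3R) enantiomer, which is 24, where the route is rejoined.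

Risk 2, step 11. The anti-selectivity and ee are precedented for α-methoxy silyl ketene acetals, not for this ketone-derived enol silane. The fallback runs the aldol on a thioester, where tin-triflate/chiral-diamine anti-selective aldols of α-alkoxy ketene silyl thioacetals are established, and makes the aryl ketone afterwards. It sets out from 20 and 6. Methoxyacetyl chloride and ethanethiol (pyridine) give S-ethyl 2-methoxyethanethioate F7, and LDA/TMSCl converts it into {[(Z)-1-(ethylsulfanyl)-2-methoxyethenyl]oxy}(trimethyl)silane F8. Sn(OTf)2, Bu2Sn(OAc)2 and the chiral diamine 1-methyl-2-[(naphthalen-1-ylamino)methyl]pyrrolidine, in the enantiomeric form that gives the 3R carbinol, promote addition of F8 to 20 and give S-ethyl (2R,3R)-3-[3,4-dimethoxy-5-(propan-2-yloxy)phenyl]-3-hydroxy-2-methoxypropanethioate F9. Separately, 6 is converted through dianion 8 and B(OiPr)3 into (4-hydroxy-3,5-dimethoxyphenyl)boronic acid F10. Liebeskind–Srogl coupling of F9 with F10 (Pd2(dba)3, tri(2-furyl)phosphine, copper thiophene-2-carboxylate CuTC, THF) gives 22, where the route is rejoined.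

Risk 3, step 13. BCl3 may also attack the 3-, 7- or 4'-methoxy groups. The fallback separates the two dealkylations and uses a nucleophilic, chelation-controlled demethylation first. It sets out from 24. MgI2·OEt2 in toluene/Et2O at 60 °C removes only the peri methyl group next to the carbonyl (magnesium chelate, iodide as nucleophile) and gives (2R,3R)-2-[3,4-dimethoxy-5-(propan-2-yloxy)phenyl]-5,6-dihydroxy-3,7-dimethoxy-2,3-dihydro-4H-chromen-4-one F11. AlCl3 in CH2Cl2 at 0 °C then cleaves only the secondary isopropyl ether and gives 25, where the route is rejoined.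

**Further compounds**
F1 | step 12 | 2,6-dimethoxycyclohexa-2,5-diene-1,4-dione | COC1=CC(=O)C=C(OC)C1=O
F2 | step 12 | 2,6-dimethoxybenzene-1,4-diol | COc1cc(O)cc(OC)c1O
F3 | step 12 | 1-(3,6-dihydroxy-2,4-dimethoxyphenyl)-2-methoxyethan-1-iminium chloride | COCC(=[NH2+])c1c(O)cc(OC)c(O)c1OC.[Cl-]
F4 | step 12 | 1-(3,6-dihydroxy-2,4-dimethoxyphenyl)-2-methoxyethan-1-one | COCC(=O)c1c(O)cc(OC)c(O)c1OC
F5 | step 12 | (2Z)-1-(3,6-dihydroxy-2,4-dimethoxyphenyl)-3-[3,4-dimethoxy-5-(propan-2-yloxy)phenyl]-2-methoxyprop-2-en-1-one | CO/C(=C\c1cc(OC)c(OC)c(OC(C)C)c1)C(=O)c1c(O)cc(OC)c(O)c1OC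
F6 | step 12 | racemic trans-2-[3,4-dimethoxy-5-(propan-2-yloxy)phenyl]-6-hydroxy-3,5,7-trimethoxy-2,3-dihydro-4H-chromen-4-one (1:1 mixture of the 2R,3R and 2S,3S forms) | COc1cc2c(c(OC)c1O)C(=O)[C@H](OC)[C@@H](c1cc(OC(C)C)c(OC)c(OC)c1)O2.COc1cc2c(c(OC)c1O)C(=O)[C@@H](OC)[C@H](c1cc(OC(C)C)c(OC)c(OC)c1)O2
F7 | step 11 | S-ethyl 2-methoxyethanethioate | CCSC(=O)COC
F8 | step 11 | {[(Z)-1-(ethylsulfanyl)-2-methoxyethenyl]oxy}(trimethyl)silane | CCS/C(O[Si](C)(C)C)=C\OC
F9 | step 11 | S-ethyl (2R,3R)-3-[3,4-dimethoxy-5-(propan-2-yloxy)phenyl]-3-hydroxy-2-methoxypropanethioate | CCSC(=O)[C@H](OC)[C@@H](c1cc(OC(C)C)c(OC)c(OC)c1)O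
F10 | step 11 | (4-hydroxy-3,5-dimethoxyphenyl)boronic acid | COc1cc(cc(OC)c1O)B(O)O
F11 | step 13 | (2R,3R)-2-[3,4-dimethoxy-5-(propan-2-yloxy)phenyl]-5,6-dihydroxy-3,7-dimethoxy-2,3-dihydro-4H-chromen-4-one | COc1cc2c(c(O)c1O)C(=O)[C@H](OC)[C@@H](c1cc(OC(C)C)c(OC)c(OC)c1)O2
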